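Start from the early times of Thursday's run, the one flask already read; it stands here with the flasks asked about.

| flask | starting complex | incoming ligand | capture agent | remark | time |
|---|---|---|---|---|---|
| Thursday's | 0.069 M | 0.0756 M | 3.15 mM | run made earlier |  |
| grey | 0.015 M | 0.0400 M | 6.00 mM |  | 2.0 min |
| blue | 0.063 M | 0.0756 M | 3.15 mM |  | 2.0 min |
| green | 0.020 M | 0.0756 M | 10.0 mM |  | 2.0 min |
| ochre | 0.12 M | 0.0250 M | 5.00 mM |  | 2.0 min |
| teal | 0.040 M | 0.150 M | 3.15 mM |  | 2.0 min |

Thursday's run (percent of the starting complex charged)

| time / s | complex with two exchanged / % |
|---|---|
| 10.0 | 0.4 |
| 15.0 | 0.9 |
| 25.0 | 1.6 |
| 40.0 | 3.7 |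

(scatter of a reading: 0.3 percentage points)

- all flasks from highest to lowest amount of complex with two exchanged, in percent of the starting complex charged, at 2.0 min (grey / blue / green / ochre / teal)
- the amount of complex with two exchanged, in percent of the starting complex charged of the flask you put first, at 2.0 min
- the amount of complex with two exchanged, in percent of the starting complex charged of the flask you put last, at 2.0 min

- the analysis behind the earlier runs scatters by 0.3 percentage points, standard deviation
- a reading or a percentage of complex with two exchanged counts all its forms, free or not
- no earlier run changes the charge of incoming ligand; that part of a forecast is a guess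
- no earlier run changes the charge of capture agent; that part of a forecast is a guess

What do the early readings show? From 10.0 s to 40.0 s time grows by a factor 4.00 and the reading by a factor 9.25, faster than in proportion. So take exchanges in turn, the second product going on to further exchange, each step with the same rate constant k, first order in complex and in ligand. The ligand order is a guess, and no run tests the capture agent, so leave it aside.

How far can the ligand carry a flask? Write its balance. Each exchange takes one incoming ligand, so c(incoming ligand) equals its charge minus n·c(starting complex). Integrating gives n = [c(incoming ligand)/c(starting complex)]·[one minus exp(−k·c(starting complex)·t)], both concentrations as charged.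

What share then holds exactly two? With equal steps, n squared over two, times exp(−n), which climbs until n reaches two. Thursday's last reading gives n of about 0.312, and so a read k of 0.121 L mol⁻¹ s⁻¹, with the scatter of that reading in it.

Now carry n, the exchanges made per starting complex charged: teal 1.65, green 0.955, blue 0.720, grey 0.523, ochre 0.172. In ochre the incoming ligand is the limiting reagent, with less of it charged than of starting complex. Every n lies below two, so my order follows n, and my shares run from 26.2 % in teal down to 1.25 % in ochre.

The forecast, saying “I assumed equal rate constants”, gives teal > green > blue > grey > ochre, with 47 % first and 1.3 % last, the same order as mine but a higher top.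

The flasks give teal > green > blue > grey > ochre, with teal at 34.9 % and ochre at 0.839 %.

    starting complex + incoming ligand → leaving ligand + complex with one exchanged (k = 0.170 L mol⁻¹ s⁻¹)
    complex with one exchanged + incoming ligand → leaving ligand + complex with two exchanged (k = 0.0820 L mol⁻¹ s⁻¹)
    complex with two exchanged + incoming ligand → leaving ligand + complex with three exchanged (k = 0.0800 L mol⁻¹ s⁻¹)
    complex with three exchanged + incoming ligand → leaving ligand + complex with four exchanged (k = 0.0640 L mol⁻¹ s⁻¹)
    complex with one exchanged + capture agent → trapped intermediate (k = 0.0760 L mol⁻¹ s⁻¹)
    starting complex + complex with two exchanged ⇌ idle adduct, settled at all times (K = 330 L mol⁻¹)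

Teal stands above my share. Its incoming ligand is down to 65 % of its charge, so the balance puts n at 1.30, below the reckoned 1.65.

For teal stopped at 80 s, the same reckoning gives n of 1.21 and a share of 21.8 %. That flask gives 26.9 %.

All runs were generated by integration for substances that don't exist, noise included.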